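**Retrosynthetic overview**
- The pyran ring is formed last, by 6-endo addition of the C1 hydroxyl to the alkyne of an ynenone.
- The ynenone comes from a late Sonogashira coupling (C4–C4a) of a side-chain enyne and a carbocyclic β-triflyloxy α-chloro enone, each bringing 13 non-hydrogen atoms.
- Carbocycle: Evans crotonate aldol (C8a), ring-closing metathesis to a δ-lactone template, anti dihydroxylation (C7, C8), lactone opening, Claisen ring closure, chlorination, enol triflation.
- Side chain: Brown (Z)-crotylboration of tiglic aldehyde, hydroboration and cycloetherification (oxolane), ozonolysis, chelation-controlled ethynylation (carbinol), then extension to the E-enyne.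
- Ring order: oxolane; in parallel lactone template, then carbocycle (ring A); pyran (ring B) last.

Assumption: locants C1–C8a are those of the isochromenone core of the target; chiral controllers, the oxazolidinone auxiliary and protecting-group reagents are treated as reagents and carry no number; the 2-chloro-1,3-dione is drawn as one enol tautomer.

**Side-chain branch**

Step 1
Reactants: 1 cis-but-2-ene; 2 (2E)-2-methylbut-2-enal (tiglic aldehyde)
Product: 5 (3S,4R,5E)-3,5-dimethylhepta-1,5-dien-4-ol, via (Z)-crotylpotassium 3 (not isolated), via (Z)-crotyldiisopinocampheylborane 4 (not isolated)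
Conditions: 1, KOtBu, n-BuLi, THF, −78 to −45 °C; (+)-Ipc2BOMe (from (−)-α-pinene), −78 °C; BF3·OEt2; 2, −78 °C; NaOH, H2O2, rt
Reagents that add atoms: none
Why: Brown asymmetric crotylboration through a closed chair transition state, in which the Z-crotyl geometry gives the syn (3S,4R) pair and the isopinocampheyl groups fix its absolute sense (future oxolane C3 and C2).

Step 2
Reactants: 5
Product: 7 (3S,4R,5E)-3,5-dimethylhept-5-ene-1,4-diol, via bis(9-BBN) adduct 6 (not isolated)
Conditions: 9-BBN (2.3 equiv), THF, 0 °C to rt; NaOH, H2O2, 0 °C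
Reagents that add atoms: hydrogen peroxide, OO
Why: anti-Markovnikov hydroboration–oxidation in which 9-BBN takes only the monosubstituted vinyl group and leaves the trisubstituted alkene and both stereocentres untouched.

Step 3
Reactants: 7
Product: 9 (2R,3S)-2-[(2E)-but-2-en-2-yl]-3-methyloxolane, via primary tosylate 8 (not isolated)
Conditions: TsCl (1.1 equiv), pyridine, 0 °C, then 50 °C
Reagents that add atoms: none
Why: selective sulfonylation of the primary alcohol followed by 5-exo-tet Williamson cycloetherification at the primary carbon, so both stereocentres are retained and the syn pair becomes the 2,3-cis oxolane.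

Step 4
Reactants: 9
Product: 11 1-[(2R,3S)-3-methyloxolan-2-yl]ethan-1-one, via secondary ozonide 10 (not isolated)
Conditions: O3, CH2Cl2, −78 °C; Me2S, −78 °C to rt
Reagents that add atoms: ozone, [O-][O+]=O
Why: ozonolysis with reductive work-up unmasks the acetyl group under cold neutral conditions, so the epimerisable cis α-alkoxy ketone is not equilibrated.

Step 5
Reactants: 11
Product: 12 (2R)-2-[(2R,3S)-3-methyloxolan-2-yl]but-3-yn-2-ol
Conditions: MgBr2·OEt2, CH2Cl2, −78 °C; HC≡CMgBr (THF), −78 to −30 °C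
Reagents that add atoms: ethynylmagnesium bromide, C#C[Mg]Br
Why: Cram-chelate-controlled Grignard addition in which magnesium bridges the ketone and ring oxygens and the alkynyl group enters from the face of H-2, opposite ring carbon C3, giving the (R)-carbinol.

Step 6
Reactants: 12
Product: 13 (2R,3E)-2-[(2R,3S)-3-methyloxolan-2-yl]-4-(tributylstannyl)but-3-en-2-ol
Conditions: Bu3SnH, PdCl2(PPh3)2 (2 mol %), THF, 0 °C to rt
Reagents that add atoms: tributyltin hydride, CCCC[SnH](CCCC)CCCC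
Why: palladium-catalysed syn hydrostannation in which the bulky tertiary carbinol steers tin to the terminal carbon, giving the E-vinylstannane.

Step 7
Reactants: 13
Product: 14 (2R,3E)-4-iodo-2-[(2R,3S)-3-methyloxolan-2-yl]but-3-en-2-ol
Conditions: I2, CH2Cl2, 0 °C
Reagents that add atoms: iodine, I-I
Why: iododestannylation is an ipso substitution that keeps the E geometry.

Step 8
Reactants: 14
Product: 15 (2R,3E)-2-[(2R,3S)-3-methyloxolan-2-yl]-6-(trimethylsilyl)hex-3-en-5-yn-2-ol
Conditions: HC≡CSiMe3, Pd(PPh3)4 (3 mol %), CuI (6 mol %), Et3N, THF, rt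
Reagents that add atoms: ethynyl(trimethyl)silane, C#C[Si](C)(C)C
Why: Sonogashira coupling of a vinyl iodide is stereoretentive and tolerates the free tertiary alcohol.

Step 9
Reactants: 15
Product: 16 (2R,3E)-2-[(2R,3S)-3-methyloxolan-2-yl]hex-3-en-5-yn-2-ol
Conditions: K2CO3, MeOH, rt
Reagents that add atoms: none
Why: base-catalysed methanolysis (protodesilylation) of the alkynylsilane frees the terminal alkyne and touches nothing else.

**Carbocycle branch**

Step 10
Reactants: 17 (2E)-but-2-enoyl chloride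
Product: 18 (4S)-4-benzyl-3-[(2E)-but-2-enoyl]-1,3-oxazolidin-2-one
Conditions: (S)-4-benzyl-1,3-oxazolidin-2-one, n-BuLi, THF, −78 °C; then 17, −78 to 0 °C
Reagents that add atoms: (S)-4-benzyl-1,3-oxazolidin-2-one, O=C1N[C@@H](Cc2ccccc2)CO1
Why: N-acylation of the lithiated Evans auxiliary by the acid chloride.

Step 11
Reactants: 18; 19 acetaldehyde
Product: 21 (4S)-4-benzyl-3-[(2S,3R)-2-ethenyl-3-hydroxybutanoyl]-1,3-oxazolidin-2-one, via dibutylboron dienolate 20 (not isolated)
Conditions: Bu2BOTf, Et3N, CH2Cl2, −78 to 0 °C; 19, −78 to 0 °C; pH 7 buffer, MeOH, H2O2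
Reagents that add atoms: none
Why: Evans syn aldol in which the boron dienolate reacts at its α-carbon through a Zimmerman–Traxler chair on the face left open by the benzyl group, fixing the future C8a (the carbinol centre is oxidised away later).

Step 12
Reactants: 21
Product: 22 (2R,3R)-2-ethenylbutane-1,3-diol
Conditions: LiBH4, MeOH (1 equiv), Et2O, 0 °C
Reagents that add atoms: none
Why: reductive cleavage of the imide gives the primary alcohol and releases the auxiliary without touching a stereocentre.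

Step 13
Reactants: 22; 23 2-methylprop-2-enoyl chloride (methacryloyl chloride)
Product: 24 (2R,3R)-2-ethenyl-3-hydroxybutyl 2-methylprop-2-enoate
Conditions: 23 (1.05 equiv), 2,4,6-collidine, CH2Cl2, −78 to −20 °C
Reagents that add atoms: none
Why: kinetically selective acylation of the primary over the secondary hydroxyl by an acid chloride with a hindered pyridine base.

Step 14
Reactants: 24
Product: 25 (5R)-5-[(1R)-1-hydroxyethyl]-3-methyl-5,6-dihydro-2H-pyran-2-one
Conditions: second-generation Grubbs catalyst RuCl2(=CHPh)(H2IMes)(PCy3) (5 mol %), CH2Cl2 (0.01 M), 40 °C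
Reagents that add atoms: none
Why: ring-closing metathesis of the vinyl group onto the methacrylate gives the unsaturated δ-lactone, driven by loss of ethene.

Step 15
Reactants: 25
Product: 26 (3R,4R,5R)-3,4-dihydroxy-5-[(1R)-1-hydroxyethyl]-3-methyloxan-2-one
Conditions: K2OsO2(OH)4 (2 mol %), NMO, citric acid, t-BuOH/H2O (1:1), rt
Reagents that add atoms: N-methylmorpholine N-oxide (oxygen passed on through OsO4), C[N+]1([O-])CCOCC1; water, O
Why: catalytic OsO4 syn dihydroxylation on the ring face anti to the C5 substituent sets C7 and C8 as the cis diol trans to the hydroxyethyl group.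

Step 16
Reactants: 26
Product: 27 (3aR,7R,7aR)-7-[(1R)-1-hydroxyethyl]-2,2,3a-trimethyltetrahydro-4H-[1,3]dioxolo[4,5-c]pyran-4-one (the 3,4-O-isopropylidene derivative of 26)
Conditions: 2,2-dimethoxypropane, CSA (5 mol %), acetone, rt
Reagents that add atoms: 2,2-dimethoxypropane, COC(C)(C)OC
Why: thermodynamic acetonide formation selects the cis-vicinal diol (five-membered dioxolane) over the 1,3-diol.

Step 17
Reactants: 27
Product: 28 (4R,5R)-5-[(2R,3R)-1,3-dihydroxybutan-2-yl]-N-methoxy-N,2,2,4-tetramethyl-1,3-dioxolane-4-carboxamide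
Conditions: MeNH(OMe)·HCl, AlMe3, CH2Cl2, 0 °C to rt; aq. potassium sodium tartrate
Reagents that add atoms: N,O-dimethylhydroxylamine hydrochloride, CNOC.Cl
Why: Weinreb aminolysis by MeClAl–N(OMe)Me opens the lactone to the acyclic amide and frees the C1 hydroxyl (a lactone isomer from acyl migration would give the same product).

Step 18
Reactants: 28
Product: 29 (4R,5R)-5-[(2R,3R)-1-{[tert-butyl(dimethyl)silyl]oxy}-3-hydroxybutan-2-yl]-N-methoxy-N,2,2,4-tetramethyl-1,3-dioxolane-4-carboxamide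
Conditions: TBSCl (1.05 equiv), imidazole, CH2Cl2, 0 °C
Reagents that add atoms: tert-butyl(chloro)dimethylsilane, CC(C)(C)[Si](C)(C)Cl
Why: sterically controlled silylation of the primary over the secondary alcohol.

Step 19
Reactants: 29
Product: 30 (4R,5R)-5-[(2S)-1-{[tert-butyl(dimethyl)silyl]oxy}-3-oxobutan-2-yl]-N-methoxy-N,2,2,4-tetramethyl-1,3-dioxolane-4-carboxamide
Conditions: Dess–Martin periodinane, NaHCO3, CH2Cl2, 0 °C to rt
Reagents that add atoms: none
Why: buffered Dess–Martin oxidation gives the methyl ketone without epimerising C8a or eliminating a β-oxygen (the new descriptor at C8a is only a priority change).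

Step 20
Reactants: 30
Product: 32 (3aR,7S,7aR)-7-({[tert-butyl(dimethyl)silyl]oxy}methyl)-2,2,3a-trimethyl-3a,7a-dihydro-1,3-benzodioxole-4,6(5H,7H)-dione, via lithium enolate 31 (not isolated)
Conditions: LiN(SiMe3)2 (2.5 equiv), THF, −78 to 0 °C; aq. NH4Cl
Reagents that add atoms: none
Why: intramolecular Claisen (Dieckmann-type) condensation in which the kinetic methyl-ketone enolate acylates on the Weinreb amide (6-exo-trig) and closes the carbocycle cis-fused to the dioxolane, with no new stereocentre.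

Step 21
Reactants: 32
Product: 33 (3aR,7S,7aR)-7-({[tert-butyl(dimethyl)silyl]oxy}methyl)-5-chloro-6-hydroxy-2,2,3a-trimethyl-7,7a-dihydro-1,3-benzodioxol-4(3aH)-one (enol form)
Conditions: NCS (1.0 equiv), CH2Cl2, 0 °C
Reagents that add atoms: N-chlorosuccinimide, O=C1CCC(=O)N1Cl
Why: electrophilic α-chlorination of the enolised 1,3-dione at C5, the only doubly activated carbon.

Step 22
Reactants: 33
Product: 34 (3aR,7S,7aR)-7-({[tert-butyl(dimethyl)silyl]oxy}methyl)-5-chloro-2,2,3a-trimethyl-4-oxo-3a,4,7,7a-tetrahydro-1,3-benzodioxol-6-yl trifluoromethanesulfonate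
Conditions: Tf2O (1.1 equiv), pyridine, CH2Cl2, −78 to 0 °C
Reagents that add atoms: trifluoromethanesulfonic anhydride, O=S(=O)(OS(=O)(=O)C(F)(F)F)C(F)(F)F
Why: O-sulfonylation of the dione enolate at the less hindered oxygen (on C4a, next to the C8a methine) and not at the oxygen on C6 beside quaternary C7, which leaves the ketone at C6.

Step 23
Reactants: 34
Product: 35 (4R,5R,6S)-2-chloro-4,5-dihydroxy-6-(hydroxymethyl)-4-methyl-3-oxocyclohex-1-en-1-yl trifluoromethanesulfonate
Conditions: CF3CO2H/H2O (9:1), 0 °C to rt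
Reagents that add atoms: none
Why: acid hydrolysis removes the acetonide and the silyl ether in one operation before the acid-sensitive side chain is attached, and the vinyl sulfonate should survive brief aqueous acid.

**Coupling and last ring**

Step 24
Reactants: 35; 16
Product: 36 (4S,5R,6R)-2-chloro-5,6-dihydroxy-4-(hydroxymethyl)-3-{(3E,5R)-5-hydroxy-5-[(2R,3S)-3-methyloxolan-2-yl]hex-3-en-1-yn-1-yl}-6-methylcyclohex-2-en-1-one
Conditions: Pd(PPh3)4 (5 mol %), CuI (10 mol %), i-Pr2NEt, DMF, rt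
Reagents that add atoms: none
Why: Sonogashira coupling in which zerovalent palladium inserts into the activated C–OTf bond much faster than into the vinyl C–Cl bond and free hydroxyls are tolerated (partial closure to 37 in the flask would be harmless).

Step 25
Reactants: 36
Product: 37 (7R,8R,8aS)-5-chloro-7,8-dihydroxy-3-{(1E,3R)-3-hydroxy-3-[(2R,3S)-3-methyloxolan-2-yl]but-1-en-1-yl}-7-methyl-1,7,8,8a-tetrahydro-6H-isochromen-6-one
Conditions: Ph3PAuNTf2 (5 mol %), CH2Cl2/THF, rt
Reagents that add atoms: none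
Why: gold-catalysed 6-endo-dig hydroalkoxylation (formally an oxa-1,6-addition to the ynenone) in which the C1 hydroxyl attacks C3, the only mode that gives an unstrained fused ring, with all stereocentres carried through.

**Compound list**

1 | cis-but-2-ene | C/C=C\C | starting material
2 | (2E)-2-methylbut-2-enal (tiglic aldehyde) | C/C=C(\C)C=O | starting material
3 | (Z)-but-2-en-1-ylpotassium | C/C=C\C[K] | intermediate (not isolated)
4 | [(2Z)-but-2-en-1-yl]bis(isopinocampheyl)borane, Ipc from (−)-α-pinene | C/C=C\CB([C@H]1C[C@H]2C[C@@H]([C@@H]1C)C2(C)C)[C@H]1C[C@H]2C[C@@H]([C@@H]1C)C2(C)C | intermediate (not isolated)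
5 | (3S,4R,5E)-3,5-dimethylhepta-1,5-dien-4-ol | C=C[C@H](C)[C@@H](O)/C(C)=C/C | intermediate
6 | 9-[(3S,4R,5E)-4-(9-borabicyclo[3.3.1]nonan-9-yloxy)-3,5-dimethylhept-5-en-1-yl]-9-borabicyclo[3.3.1]nonane | C1CC2CCCC(C1)B2CC[C@H](C)[C@@H](OB1C2CCCC1CCC2)/C(C)=C/C | intermediate (not isolated)
7 | (3S,4R,5E)-3,5-dimethylhept-5-ene-1,4-diol | OCC[C@H](C)[C@@H](O)/C(C)=C/C | intermediate
8 | (3S,4R,5E)-4-hydroxy-3,5-dimethylhept-5-en-1-yl 4-methylbenzenesulfonate | Cc1ccc(cc1)S(=O)(=O)OCC[C@H](C)[C@@H](O)/C(C)=C/C | intermediate (not isolated)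
9 | (2R,3S)-2-[(2E)-but-2-en-2-yl]-3-methyloxolane | C[C@H]1CCO[C@H]1/C(C)=C/C | intermediate
10 | 3,5-dimethyl-3-[(2R,3S)-3-methyloxolan-2-yl]-1,2,4-trioxolane | C[C@H]1CCO[C@H]1C1(C)OOC(C)O1 | intermediate (not isolated)
11 | 1-[(2R,3S)-3-methyloxolan-2-yl]ethan-1-one | C[C@H]1CCO[C@H]1C(C)=O | intermediate
12 | (2R)-2-[(2R,3S)-3-methyloxolan-2-yl]but-3-yn-2-ol | C[C@H]1CCO[C@H]1[C@](C)(O)C#C | intermediate
13 | (2R,3E)-2-[(2R,3S)-3-methyloxolan-2-yl]-4-(tributylstannyl)but-3-en-2-ol | C[C@H]1CCO[C@H]1[C@](C)(O)/C=C/[Sn](CCCC)(CCCC)CCCC | intermediate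
14 | (2R,3E)-4-iodo-2-[(2R,3S)-3-methyloxolan-2-yl]but-3-en-2-ol | C[C@H]1CCO[C@H]1[C@](C)(O)/C=C/I | intermediate
15 | (2R,3E)-2-[(2R,3S)-3-methyloxolan-2-yl]-6-(trimethylsilyl)hex-3-en-5-yn-2-ol | C[C@H]1CCO[C@H]1[C@](C)(O)/C=C/C#C[Si](C)(C)C | intermediate
16 | (2R,3E)-2-[(2R,3S)-3-methyloxolan-2-yl]hex-3-en-5-yn-2-ol | C[C@H]1CCO[C@H]1[C@](C)(O)/C=C/C#C | intermediate
17 | (2E)-but-2-enoyl chloride | C/C=C/C(Cl)=O | starting material
18 | (4S)-4-benzyl-3-[(2E)-but-2-enoyl]-1,3-oxazolidin-2-one | C/C=C/C(=O)N1[C@@H](Cc2ccccc2)COC1=O | intermediate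
19 | acetaldehyde | CC=O | starting material
20 | (4S)-4-benzyl-3-{(1Z)-1-[(dibutylboranyl)oxy]buta-1,3-dien-1-yl}-1,3-oxazolidin-2-one | C=C/C=C(\OB(CCCC)CCCC)N1[C@@H](Cc2ccccc2)COC1=O | intermediate (not isolated)
21 | (4S)-4-benzyl-3-[(2S,3R)-2-ethenyl-3-hydroxybutanoyl]-1,3-oxazolidin-2-one | C=C[C@@H]([C@@H](C)O)C(=O)N1[C@@H](Cc2ccccc2)COC1=O | intermediate
22 | (2R,3R)-2-ethenylbutane-1,3-diol | C=C[C@@H]([C@@H](C)O)CO | intermediate
23 | 2-methylprop-2-enoyl chloride | CC(=C)C(Cl)=O | starting material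
24 | (2R,3R)-2-ethenyl-3-hydroxybutyl 2-methylprop-2-enoate | C=C[C@@H]([C@@H](C)O)COC(=O)C(C)=C | intermediate
25 | (5R)-5-[(1R)-1-hydroxyethyl]-3-methyl-5,6-dihydro-2H-pyran-2-one | CC1=C[C@@H]([C@@H](C)O)COC1=O | intermediate
26 | (3R,4R,5R)-3,4-dihydroxy-5-[(1R)-1-hydroxyethyl]-3-methyloxan-2-one | O=C1[C@](C)(O)[C@H](O)[C@@H]([C@@H](C)O)CO1 | intermediate
27 | (3aR,7R,7aR)-7-[(1R)-1-hydroxyethyl]-2,2,3a-trimethyltetrahydro-4H-[1,3]dioxolo[4,5-c]pyran-4-one | O=C1[C@]2(C)OC(C)(C)O[C@@H]2[C@@H]([C@@H](C)O)CO1 | intermediate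
28 | (4R,5R)-5-[(2R,3R)-1,3-dihydroxybutan-2-yl]-N-methoxy-N,2,2,4-tetramethyl-1,3-dioxolane-4-carboxamide | CON(C)C(=O)[C@]1(C)OC(C)(C)O[C@@H]1[C@@H]([C@@H](C)O)CO | intermediate
29 | (4R,5R)-5-[(2R,3R)-1-{[tert-butyl(dimethyl)silyl]oxy}-3-hydroxybutan-2-yl]-N-methoxy-N,2,2,4-tetramethyl-1,3-dioxolane-4-carboxamide | CON(C)C(=O)[C@]1(C)OC(C)(C)O[C@@H]1[C@@H]([C@@H](C)O)CO[Si](C)(C)C(C)(C)C | intermediate
30 | (4R,5R)-5-[(2S)-1-{[tert-butyl(dimethyl)silyl]oxy}-3-oxobutan-2-yl]-N-methoxy-N,2,2,4-tetramethyl-1,3-dioxolane-4-carboxamide | CON(C)C(=O)[C@]1(C)OC(C)(C)O[C@@H]1[C@@H](C(C)=O)CO[Si](C)(C)C(C)(C)C | intermediate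
31 | lithium enolate of 30 (terminal, C5=C4a–OLi) | CON(C)C(=O)[C@]1(C)OC(C)(C)O[C@@H]1[C@@H](C(=C)O[Li])CO[Si](C)(C)C(C)(C)C | intermediate (not isolated)
32 | (3aR,7S,7aR)-7-({[tert-butyl(dimethyl)silyl]oxy}methyl)-2,2,3a-trimethyl-3a,7a-dihydro-1,3-benzodioxole-4,6(5H,7H)-dione | O=C1CC(=O)[C@]2(C)OC(C)(C)O[C@@H]2[C@@H]1CO[Si](C)(C)C(C)(C)C | intermediate
33 | (3aR,7S,7aR)-7-({[tert-butyl(dimethyl)silyl]oxy}methyl)-5-chloro-6-hydroxy-2,2,3a-trimethyl-7,7a-dihydro-1,3-benzodioxol-4(3aH)-one | OC1=C(Cl)C(=O)[C@]2(C)OC(C)(C)O[C@@H]2[C@@H]1CO[Si](C)(C)C(C)(C)C | intermediate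
34 | (3aR,7S,7aR)-7-({[tert-butyl(dimethyl)silyl]oxy}methyl)-5-chloro-2,2,3a-trimethyl-4-oxo-3a,4,7,7a-tetrahydro-1,3-benzodioxol-6-yl trifluoromethanesulfonate | O=S(=O)(OC1=C(Cl)C(=O)[C@]2(C)OC(C)(C)O[C@@H]2[C@@H]1CO[Si](C)(C)C(C)(C)C)C(F)(F)F | intermediate
35 | (4R,5R,6S)-2-chloro-4,5-dihydroxy-6-(hydroxymethyl)-4-methyl-3-oxocyclohex-1-en-1-yl trifluoromethanesulfonate | O=S(=O)(OC1=C(Cl)C(=O)[C@](C)(O)[C@H](O)[C@@H]1CO)C(F)(F)F | intermediate
36 | (4S,5R,6R)-2-chloro-5,6-dihydroxy-4-(hydroxymethyl)-3-{(3E,5R)-5-hydroxy-5-[(2R,3S)-3-methyloxolan-2-yl]hex-3-en-1-yn-1-yl}-6-methylcyclohex-2-en-1-one | C[C@H]1CCO[C@H]1[C@](C)(O)/C=C/C#CC1=C(Cl)C(=O)[C@](C)(O)[C@H](O)[C@@H]1CO | intermediate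
37 | (7R,8R,8aS)-5-chloro-7,8-dihydroxy-3-{(1E,3R)-3-hydroxy-3-[(2R,3S)-3-methyloxolan-2-yl]but-1-en-1-yl}-7-methyl-1,7,8,8a-tetrahydro-6H-isochromen-6-one | C[C@H]1CCO[C@H]1[C@](C)(O)/C=C/C1=CC2=C(Cl)C(=O)[C@](C)(O)[C@H](O)[C@@H]2CO1 | target

**Totals**

Total step count: 25.
Longest linear sequence: 16 steps (17 to 37, steps 10–25). The other branch is 11 steps (steps 1–9, then 24 and 25).

**Steps most likely to fail, with fallbacks**

Step 20 (Claisen ring closure). The enolate may equilibrate towards C8a and eliminate a β-oxygen, and the amide carbonyl sits beside a quaternary carbon. The fallback replaces acylation by an aldol–oxidation sequence and sets out from 30. Trapping the kinetic enolate in the flask (LiN(SiMe3)2, Et3SiCl, THF, −78 °C) gives the triethylsilyl enol ether F1. Reduction of the Weinreb amide (i-Bu2AlH, THF, −78 °C) gives the aldehyde F2. An intramolecular Mukaiyama aldol (BF3·OEt2, CH2Cl2, −78 °C) closes the ring to the β-hydroxy ketone F3, formed as both carbinol epimers. Dess–Martin oxidation of the carbinol brings the material back to the route at 32.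

Step 22 (enol triflation). The chloro-dione enolate is a poor nucleophile, the two oxygens may not be fully distinguished, and the product is a labile vinylogous acyl triflate. The fallback replaces O-sulfonylation by deoxychlorination and sets out from 33. Ph3P and CCl4 (MeCN, rt) give the 2,3-dichloro enone F4, in which chloride has entered by addition–elimination at the less hindered ring carbon C4a. F4 is stable to chromatography, so a minor regioisomer can be removed. CF3CO2H/H2O then gives the dichloro enone triol F5. Sonogashira coupling of F5 with 16 at the β-chloride (Pd(PPh3)4, CuI, i-Pr2NEt, DMF, 40 °C) comes back to the route at 36.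

Step 23 (acid unmasking next to the triflate). Aqueous acid could hydrolyse the vinylogous acyl triflate back to the dione before the acetonide is gone. The fallback inverts the order of coupling and deprotection and sets out from 34. Sonogashira coupling of 34 with 16 (Pd(PPh3)4, CuI, i-Pr2NEt, DMF, rt) gives the protected ynenone F6. Hydrolysis of the acetonide and silyl ether (CF3CO2H/H2O/THF, 0 °C) then returns to the route at 36.

**Further compounds**

F1 | step 20 | (4R,5R)-5-[(2S)-1-{[tert-butyl(dimethyl)silyl]oxy}-3-[(triethylsilyl)oxy]but-3-en-2-yl]-N-methoxy-N,2,2,4-tetramethyl-1,3-dioxolane-4-carboxamide | CON(C)C(=O)[C@]1(C)OC(C)(C)O[C@@H]1[C@@H](C(=C)O[Si](CC)(CC)CC)CO[Si](C)(C)C(C)(C)C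
F2 | step 20 | (4R,5R)-5-[(2S)-1-{[tert-butyl(dimethyl)silyl]oxy}-3-[(triethylsilyl)oxy]but-3-en-2-yl]-2,2,4-trimethyl-1,3-dioxolane-4-carbaldehyde | O=C[C@]1(C)OC(C)(C)O[C@@H]1[C@@H](C(=C)O[Si](CC)(CC)CC)CO[Si](C)(C)C(C)(C)C
F3 | step 20 | (3aS,7S,7aR)-7-({[tert-butyl(dimethyl)silyl]oxy}methyl)-4-hydroxy-2,2,3a-trimethylhexahydro-1,3-benzodioxol-6-one (both C4 epimers) | O=C1CC(O)[C@]2(C)OC(C)(C)O[C@@H]2[C@@H]1CO[Si](C)(C)C(C)(C)C
F4 | step 22 | (3aR,7S,7aR)-7-({[tert-butyl(dimethyl)silyl]oxy}methyl)-5,6-dichloro-2,2,3a-trimethyl-7,7a-dihydro-1,3-benzodioxol-4(3aH)-one | ClC1=C(Cl)C(=O)[C@]2(C)OC(C)(C)O[C@@H]2[C@@H]1CO[Si](C)(C)C(C)(C)C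
F5 | step 22 | (4S,5R,6R)-2,3-dichloro-5,6-dihydroxy-4-(hydroxymethyl)-6-methylcyclohex-2-en-1-one | ClC1=C(Cl)C(=O)[C@](C)(O)[C@H](O)[C@@H]1CO
F6 | step 23 | (3aR,7S,7aR)-7-({[tert-butyl(dimethyl)silyl]oxy}methyl)-5-chloro-6-{(3E,5R)-5-hydroxy-5-[(2R,3S)-3-methyloxolan-2-yl]hex-3-en-1-yn-1-yl}-2,2,3a-trimethyl-7,7a-dihydro-1,3-benzodioxol-4(3aH)-one | C[C@H]1CCO[C@H]1[C@](C)(O)/C=C/C#CC1=C(Cl)C(=O)[C@]2(C)OC(C)(C)O[C@@H]2[C@@H]1CO[Si](C)(C)C(C)(C)C
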